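**Plan**
- Retrosynthesis: the O–S bond of a phenol mesylate is cut first, then C4–Cl is traced back to C4–NH2 (Sandmeyer), then all four C–Br bonds (C3, C5, C4', C2') are cut in one operation, and last the C4–N bond is cut back to commercial 2-phenoxyphenol (1).
- Forward: no ring is formed and the diaryl ether is bought intact. Nitrogen is put on C4 para to the OH, the OH is masked as a mesylate, the nitro group is reduced, four bromines are introduced in one pot, NH2 is exchanged for Cl and the mesylate is removed.
- Enabling feature: on ring A both bromines (C3, C5) flank C4 and lie meta to the C1 oxygen; on ring B both bromines (C2', C4') lie ortho and para to the ether oxygen. An NH2 group at C4 therefore makes all four positions the innate sites of electrophilic attack, and it is afterwards converted into the C4 chlorine.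
- Stereochemistry: the target is achiral, so nothing has to be controlled.

Key step: step 4

Remark: ring A is the phenol ring (C1 bears the OH, C2 the ether oxygen); ring B is the phenoxy ring with primed positions. 2-Phenoxyphenol is assumed to be purchasable.

**Step 1**
Reactants: 1 2-phenoxyphenol; 2 sodium nitrite; 3 nitric acid
Product: 5 4-nitro-2-phenoxyphenol, via 4-nitroso-2-phenoxyphenol 4 (not isolated)
Conditions: NaNO2 (1.1 equiv), H2SO4, AcOH/H2O, 0–5 °C; then 30% HNO3 (1.5 equiv), 35 °C
Reagents that add atoms: sodium nitrite, [Na+].[O-]N=O (N and one O); nitric acid, O[N+](=O)[O-] (second O of the nitro group)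
Why: Nitrosation by NO+ is an electrophilic aromatic substitution too weak to touch ring B and should attack the phenol almost only para to OH (C4), and dilute nitric acid then oxidizes the nitrosophenol (quinone monooxime tautomer) to the nitrophenol, which avoids the ortho/para mixture of a direct nitration.

**Step 2**
Reactants: 5 4-nitro-2-phenoxyphenol; 6 methanesulfonyl chloride
Product: 7 4-nitro-2-phenoxyphenyl methanesulfonate
Conditions: MsCl (1.2 equiv), Et3N (1.5 equiv), CH2Cl2, 0 → 20 °C
Reagents that add atoms: methanesulfonyl chloride, CS(=O)(=O)Cl
Why: O-Sulfonylation of the acidic nitrophenol with MsCl and Et3N should be fast and clean, and the mesylate later shields the oxygen from oxidation and switches off its ortho-directing effect toward C6.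

**Step 3**
Reactants: 7 4-nitro-2-phenoxyphenyl methanesulfonate
Product: 8 4-amino-2-phenoxyphenyl methanesulfonate
Conditions: H2 (1 atm), 10% Pd/C, EtOAc, 20 °C
Reagents that add atoms: none
Why: Catalytic hydrogenation of an aromatic nitro group over Pd/C should be chemoselective because the aryl mesylate and the diaryl ether are inert to H2 at 1 atm and no halogen is present yet.

**Step 4**
Reactants: 8 4-amino-2-phenoxyphenyl methanesulfonate; 9 bromine
Product: 13 4-amino-3,5-dibromo-2-(2,4-dibromophenoxy)phenyl methanesulfonate, via ring A monobromide 10 (not isolated), via ring A dibromide 11 (not isolated), via tribromide 12 (not isolated)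
Conditions: Br2 (4.2 equiv), AcOH, 20 °C; then FeBr3 (10 mol %), 60 °C
Reagents that add atoms: bromine, BrBr
Why: Every C–Br bond should form by electrophilic aromatic substitution through a Wheland intermediate: the free NH2 group (ortho-directing, its para position blocked by OMs) and the ether oxygen (ortho to C3, para to C5) together make C5 and then C3 react with Br2 alone at 20 °C, and FeBr3-activated bromine then attacks ring B para (C4') and finally ortho (C2') to the same oxygen. The closest known reactions are the ortho,ortho-dibromination of para-substituted anilines and the Lewis acid-catalysed ortho,para-dibromination of diphenyl ethers. No ring is closed and no stereocentre is created. The step needs C3 and C5 but not C6 on ring A, which is secured because C6 is meta to both donors, ortho to the electron-withdrawing mesylate and on a ring that by then carries two bromines. It also needs ring B to stop at C4' and C2', which is secured by the stoichiometry and by the fact that the third site C6' is meta to two bromines and should react far more slowly than C2'. The mesylate keeps the para-aminophenol unit from being oxidized to a quinone imine, and the twisted, di-ortho-substituted ring A leaves the lone pair of the ether oxygen to ring B.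

**Step 5**
Reactants: 13 4-amino-3,5-dibromo-2-(2,4-dibromophenoxy)phenyl methanesulfonate; 14 tert-butyl nitrite; 15 copper dichloride CuCl2
Product: 17 3,5-dibromo-4-chloro-2-(2,4-dibromophenoxy)phenyl methanesulfonate, via arenediazonium chloride 16 (not isolated)
Conditions: t-BuONO (1.5 equiv), CuCl2 (1.2 equiv), MeCN, 60 °C
Reagents that add atoms: copper dichloride CuCl2, Cl[Cu]Cl (the chlorine); tert-butyl nitrite, CC(C)(C)ON=O (one nitrogen of intermediate 16 only, lost as N2)
Why: In this nonaqueous Sandmeyer chlorodediazoniation the alkyl nitrite diazotizes the weakly basic, di-ortho-brominated amine in situ, electron transfer from copper releases N2 and an aryl radical, and CuCl2 (divalent copper) delivers chlorine by ligand transfer, without hot aqueous chloride that could exchange the ortho bromines.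

**Step 6**
Reactants: 17 3,5-dibromo-4-chloro-2-(2,4-dibromophenoxy)phenyl methanesulfonate
Product: 18 3,5-dibromo-4-chloro-2-(2,4-dibromophenoxy)phenol
Conditions: NaOH (3 equiv), MeOH/THF/H2O, 50 °C; then 1 M HCl
Reagents that add atoms: none
Why: Hydroxide should cleave the aryl sulfonate ester at the S–O bond (sulfonate saponification, the polyhalophenoxide being a good leaving group), while the unactivated aryl halides and the diaryl ether are inert to nucleophilic aromatic substitution at this temperature.

**Compound list**
1 | 2-phenoxyphenol | Oc1ccccc1Oc1ccccc1 | starting material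
2 | sodium nitrite | [Na+].[O-]N=O | starting material
3 | nitric acid | O[N+](=O)[O-] | starting material
4 | 4-nitroso-2-phenoxyphenol | O=Nc1ccc(O)c(Oc2ccccc2)c1 | intermediate (not isolated)
5 | 4-nitro-2-phenoxyphenol | O=[N+]([O-])c1ccc(O)c(Oc2ccccc2)c1 | intermediate
6 | methanesulfonyl chloride | CS(=O)(=O)Cl | starting material
7 | 4-nitro-2-phenoxyphenyl methanesulfonate | CS(=O)(=O)Oc1ccc(cc1Oc1ccccc1)[N+](=O)[O-] | intermediate
8 | 4-amino-2-phenoxyphenyl methanesulfonate | CS(=O)(=O)Oc1ccc(N)cc1Oc1ccccc1 | intermediate
9 | bromine | BrBr | starting material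
10 | 4-amino-5-bromo-2-phenoxyphenyl methanesulfonate (ring A monobromide) | CS(=O)(=O)Oc1cc(Br)c(N)cc1Oc1ccccc1 | intermediate (not isolated)
11 | 4-amino-3,5-dibromo-2-phenoxyphenyl methanesulfonate (ring A dibromide) | CS(=O)(=O)Oc1cc(Br)c(N)c(Br)c1Oc1ccccc1 | intermediate (not isolated)
12 | 4-amino-3,5-dibromo-2-(4-bromophenoxy)phenyl methanesulfonate (tribromide) | CS(=O)(=O)Oc1cc(Br)c(N)c(Br)c1Oc1ccc(Br)cc1 | intermediate (not isolated)
13 | 4-amino-3,5-dibromo-2-(2,4-dibromophenoxy)phenyl methanesulfonate | CS(=O)(=O)Oc1cc(Br)c(N)c(Br)c1Oc1ccc(Br)cc1Br | intermediate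
14 | tert-butyl nitrite | CC(C)(C)ON=O | starting material
15 | copper dichloride CuCl2 | Cl[Cu]Cl | starting material
16 | 2,6-dibromo-3-(2,4-dibromophenoxy)-4-(methanesulfonyloxy)benzenediazonium chloride | CS(=O)(=O)Oc1cc(Br)c([N+]#N)c(Br)c1Oc1ccc(Br)cc1Br.[Cl-] | intermediate (not isolated)
17 | 3,5-dibromo-4-chloro-2-(2,4-dibromophenoxy)phenyl methanesulfonate | CS(=O)(=O)Oc1cc(Br)c(Cl)c(Br)c1Oc1ccc(Br)cc1Br | intermediate
18 | 3,5-dibromo-4-chloro-2-(2,4-dibromophenoxy)phenol | Oc1cc(Br)c(Cl)c(Br)c1Oc1ccc(Br)cc1Br | target

Total step count: 6
Longest linear sequence: 6 steps (1 → 5 → 7 → 8 → 13 → 17 → 18)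

**Steps most likely to fail**

Step 4. Bromination of ring B may stall before C2' is substituted, or the free aniline may be N-brominated and oxidized once FeBr3 and heat are applied, which would give mixtures of under- and over-brominated material. The fallback sets out from 8 and comes back at 17. It divides the brominations into two stages with the nitrogen-for-chlorine exchange between them, so that no amine is present when the Lewis acid is used. Compound 8 is treated with NBS (2.05 equiv) in MeCN at 0 °C, which should stop at 4-amino-3,5-dibromo-2-phenoxyphenyl methanesulfonate 11, now isolated. t-BuONO and CuCl2 in MeCN at 60 °C then convert 11, by way of 2,6-dibromo-4-(methanesulfonyloxy)-3-phenoxybenzenediazonium chloride F1 (not isolated), into 3,5-dibromo-4-chloro-2-phenoxyphenyl methanesulfonate F2. Br2 (2.1 equiv) with FeBr3 (5 mol %) in CH2Cl2 at 0 to 25 °C brominates ring B of F2, by way of 3,5-dibromo-2-(4-bromophenoxy)-4-chlorophenyl methanesulfonate F3 (not isolated), to give 17.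

Step 5. The aryl radical may abstract hydrogen instead of chlorine (hydrodediazoniation), diazotization of the hindered and weakly basic amine may stay incomplete, or an ortho bromine may be exchanged for chlorine at the diazonium stage. The fallback sets out from 13 and comes back at 17. It separates the formation of the N–N bond from the chloride transfer. Compound 13 is diazotized with NOBF4 in MeCN at −30 to 0 °C, in the absence of copper, alcohol and water, and Et2O precipitates 2,6-dibromo-3-(2,4-dibromophenoxy)-4-(methanesulfonyloxy)benzenediazonium tetrafluoroborate F4, which is isolated. F4 is then added to LiCl (3 equiv) with CuCl and CuCl2 (10 mol % each) in MeCN at 20 °C to give 17.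

Step 1. The electron-rich phenol may be over-oxidized to quinoid material or nitrated a second time during the nitric acid stage, or oxidation of the nitroso compound may stay incomplete. The fallback sets out from 1 and comes back at 8, passing by 5 and 7. Nitrogen is brought to C4 by azo coupling instead. Compound 1 and benzenediazonium tetrafluoroborate in aqueous NaOH/Na2CO3 at 0–5 °C should couple para to the phenoxide oxygen to give 2-phenoxy-4-(phenyldiazenyl)phenol F5. MsCl and Et3N in CH2Cl2 give 2-phenoxy-4-(phenyldiazenyl)phenyl methanesulfonate F6. Na2S2O4 in EtOH/H2O at 70 °C reduces F6, by way of 2-phenoxy-4-(2-phenylhydrazinyl)phenyl methanesulfonate F7 (not isolated), and cleaves the N–N bond to give 8 together with aniline, which is removed under high vacuum or by chromatography.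

**Further compounds**
F1 | step 4 | 2,6-dibromo-4-(methanesulfonyloxy)-3-phenoxybenzenediazonium chloride | CS(=O)(=O)Oc1cc(Br)c([N+]#N)c(Br)c1Oc1ccccc1.[Cl-]
F2 | step 4 | 3,5-dibromo-4-chloro-2-phenoxyphenyl methanesulfonate | CS(=O)(=O)Oc1cc(Br)c(Cl)c(Br)c1Oc1ccccc1
F3 | step 4 | 3,5-dibromo-2-(4-bromophenoxy)-4-chlorophenyl methanesulfonate | CS(=O)(=O)Oc1cc(Br)c(Cl)c(Br)c1Oc1ccc(Br)cc1
F4 | step 5 | 2,6-dibromo-3-(2,4-dibromophenoxy)-4-(methanesulfonyloxy)benzenediazonium tetrafluoroborate | CS(=O)(=O)Oc1cc(Br)c([N+]#N)c(Br)c1Oc1ccc(Br)cc1Br.F[B-](F)(F)F
F5 | step 1 | 2-phenoxy-4-(phenyldiazenyl)phenol | Oc1ccc(/N=N/c2ccccc2)cc1Oc1ccccc1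
F6 | step 1 | 2-phenoxy-4-(phenyldiazenyl)phenyl methanesulfonate | CS(=O)(=O)Oc1ccc(/N=N/c2ccccc2)cc1Oc1ccccc1
F7 | step 1 | 2-phenoxy-4-(2-phenylhydrazinyl)phenyl methanesulfonate | CS(=O)(=O)Oc1ccc(NNc2ccccc2)cc1Oc1ccccc1
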